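**Retrosynthetic overview**

1. The target is (2S)-naringenin whose 4'-oxygen is O-3 of kaempferol. It is released by hydrogenolysis of five benzyl ethers from flavanone 18, whose C4 ketone is restored from (2S)-flav-3-ene 16 by Markovnikov hydration and oxidation.
2. Key disconnection: O1–C2 and C3–C4 of the flavanone heterocycle are made together, with the C2 stereocentre, by an isothiourea-catalysed acyl-transfer cascade of aryl cinnamate 14 that ends with loss of CO2.
3. Enabling feature: on ring A of the flavanone half, O1 (on C8a) and C4 (on C4a) are ortho. Esterifying O1 with the cinnamoyl unit whose β- and α-carbons are C2 and C3 puts Michael donor (O1), acceptor (C2), enolate carbon (C3) and formyl acceptor (C4) in one molecule; the ester carbonyl is a traceless CO2 tether.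
4. Ester 14 comes from cinnamic acid 10 and salicylaldehyde 12; 10 comes from aldehyde 8 (Doebner), and 8 from tri-O-benzylkaempferol 6 and 4-fluorobenzaldehyde (SNAr).
5. Ring order: the kaempferol pyranone ring first (chalcone 3, flavone 4, flavonol 6), then the flavanone heterocycle (step 8), brought to the ketone level in steps 9 and 10.

Key step: step 8

Remark: Kf stands for the 5,7-bis(benzyloxy)-2-[4-(benzyloxy)phenyl]-4-oxo-4H-chromen-3-yl group (tri-O-benzylkaempferol-3-yl).

Assumption: the sense of induction in step 8 is assigned from the accepted model for α,β-unsaturated acyl isothiouronium ions (s-cis, 1,5 O···S lock, attack anti to the C2 phenyl group). If a model ester shows the opposite sense, the enantiomeric catalyst, equally available, is used.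

**Step 1**
Reactants: 1 1-[2,4-bis(benzyloxy)-6-hydroxyphenyl]ethan-1-one; 2 4-(benzyloxy)benzaldehyde
Product: 3 (2E)-1-[2,4-bis(benzyloxy)-6-hydroxyphenyl]-3-[4-(benzyloxy)phenyl]prop-2-en-1-one
Conditions: KOH, EtOH/THF, rt
Reagents that add atoms: none
Why: Claisen–Schmidt aldol condensation of the methyl ketone enolate with the non-enolisable aldehyde, the E-alkene arising from E1cB dehydration.

**Step 2**
Reactants: 3 chalcone
Product: 4 5,7-bis(benzyloxy)-2-[4-(benzyloxy)phenyl]-4H-chromen-4-one
Conditions: I2 (10 mol %), DMSO, 120 °C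
Reagents that add atoms: none
Why: Iodine/DMSO oxidative cyclisation of a 2'-hydroxychalcone (oxa-Michael closure, α-iodination and loss of HI, with DMSO re-oxidising HI) should close the kaempferol pyranone ring while the benzyl ethers survive the short heating.

**Step 3**
Reactants: 4 tri-O-benzylapigenin
Product: 6 5,7-bis(benzyloxy)-2-[4-(benzyloxy)phenyl]-3-hydroxy-4H-chromen-4-one, via flavone epoxide 5 (not isolated)
Conditions: DMDO, acetone/CH2Cl2, 0 °C to rt; then TsOH·H2O (cat.), CH2Cl2, rt
Reagents that add atoms: dimethyldioxirane, CC1(C)OO1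
Why: Dioxirane epoxidation of the chromone C2=C3 bond followed by acid-catalysed opening at C2 (oxocarbenium ion) and loss of H-3 is the established flavone-to-flavonol oxidation and installs the 3-OH.

**Step 4**
Reactants: 6 tri-O-benzylkaempferol; 7 4-fluorobenzaldehyde
Product: 8 4-(Kf-oxy)benzaldehyde
Conditions: K2CO3, DMF, 90 °C, argon
Reagents that add atoms: none
Why: Nucleophilic aromatic substitution, in which the flavonolate oxygen adds para to the formyl group (Meisenheimer intermediate) and fluoride leaves, should form the diaryl ether; oxygen is excluded because flavonolates are air-sensitive.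

**Step 5**
Reactants: 8 aldehyde; 9 malonic acid
Product: 10 (2E)-3-[4-(Kf-oxy)phenyl]prop-2-enoic acid
Conditions: pyridine, piperidine (cat.), 85 °C
Reagents that add atoms: none
Why: Knoevenagel–Doebner condensation with decarboxylation in the same pot should give the (E)-cinnamic acid, whose α- and β-carbons become C3 and C2 of the flavanone.

**Step 6**
Reactants: 11 2,4,6-trihydroxybenzaldehyde
Product: 12 2,4-bis(benzyloxy)-6-hydroxybenzaldehyde
Conditions: BnBr (2.1 equiv), K2CO3, DMF, 0 °C to rt
Reagents that add atoms: benzyl bromide, BrCc1ccccc1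
Why: Williamson etherification takes the para hydroxyl and one ortho hydroxyl, while the second ortho hydroxyl is held back by its hydrogen bond to the formyl group.

**Step 7**
Reactants: 10 cinnamic acid; 12 salicylaldehyde
Product: 14 3,5-bis(benzyloxy)-2-formylphenyl (2E)-3-[4-(Kf-oxy)phenyl]prop-2-enoate, via acid chloride 13 (not isolated)
Conditions: 1-chloro-N,N,2-trimethylprop-1-en-1-amine, CH2Cl2, 0 °C to rt; then 12, i-Pr2NEt, CH2Cl2, −20 to 0 °C
Reagents that add atoms: none
Why: Neutral acid chloride formation and O-acylation of the phenol with a hindered amine base give the aryl ester without any achiral nucleophilic acyl-transfer catalyst, which could otherwise start a racemic version of the step 8 cascade.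

**Step 8**
Reactants: 14 aryl cinnamate
Product: 16 (2S)-5,7-bis(benzyloxy)-2-[4-(Kf-oxy)phenyl]-2H-chromene, via beta-lactone 15 (not isolated)
Conditions: (2R,3S)-3-isopropyl-2-phenyl-3,4-dihydro-2H-benzo[4,5]thiazolo[3,2-a]pyrimidine [(2R,3S)-HyperBTM] (10 mol %), toluene, rt to 40 °C, dark
Reagents that add atoms: none
Why: Proposed new method: the isothiourea is N-acylated by the aryl ester of 14 and expels the 2-formyl-3,5-bis(benzyloxy)phenoxide as counter-ion of an α,β-unsaturated acyl isothiouronium; this phenoxide adds 1,4 to the β-carbon (O1–C2), the resulting ammonium enolate adds to the ortho formyl carbon (C3–C4), the aldolate lactonises onto the acyl isothiouronium to release the catalyst, and β-lactone 15 extrudes CO2 to give the C3=C4 alkene. The closest known reaction type is the isothiourea-catalysed acyl-transfer-initiated thia-Michael/aldol/β-lactonisation/decarboxylation of S-(2-formylaryl) α,β-unsaturated thioesters to 2-substituted 2H-thiochromenes, together with α,β-unsaturated acyl ammonium catalysis from aryl esters in which the released aryloxide takes part in turnover; the oxygen Michael donor is the new element. The pyran ring closes by 6-exo-trig aldol addition of the enolate carbon to the formyl group after the ion-pair oxa-Michael addition, the oxetanone closes by 4-exo-trig acyl substitution, and the retro-[2+2] loss of CO2 is driven by release of β-lactone strain and by the benzylic C4–O bond that the 5,7-dialkoxy ring A weakens. C2 is the only stereocentre that survives and it is set by the catalyst in the oxa-Michael step: the acyl isothiouronium is held s-cis and coplanar by the 1,5 O···S contact and the phenoxide adds anti to the pseudoaxial C2 phenyl group of the catalyst, which for the (2R,3S) catalyst should give 2S, while the C3 and C4 centres of 15 are erased. The step needs 1,4- over 1,2-addition of the phenoxide, secured because 1,2-addition only regenerates 14 whereas the 1,4-adduct is drained irreversibly by aldol addition, lactonisation and CO2 loss; it also needs the absence of a racemic background, secured by leaving out any achiral nucleophilic catalyst and by working in the dark so that the 2H-chromene does not ring-open.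

**Step 9**
Reactants: 16 (2S)-flav-3-ene
Product: 17 (2S)-5,7-bis(benzyloxy)-2-[4-(Kf-oxy)phenyl]-3,4-dihydro-2H-chromen-4-ol
Conditions: Co(acac)2 (20 mol %), PhSiH3, O2 (1 atm), THF/i-PrOH, 0 °C to rt; then PPh3
Reagents that add atoms: dioxygen, O=O
Why: Mukaiyama hydration by metal-hydride hydrogen-atom transfer delivers H to C3 so that the radical forms at benzylic C4 next to the dialkoxy ring A and is trapped by O2; the tetrasubstituted electron-poor chromone alkene should react far more slowly, C2 is untouched, and any ketone formed directly is the product of step 10.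

**Step 10**
Reactants: 17 flavan-4-ol (both C4 epimers)
Product: 18 (2S)-5,7-bis(benzyloxy)-2-[4-(Kf-oxy)phenyl]-2,3-dihydro-4H-chromen-4-one
Conditions: Dess–Martin periodinane, pyridine, CH2Cl2, 0 °C to rt
Reagents that add atoms: none
Why: Dess–Martin oxidation of the benzylic secondary alcohol converges both C4 epimers on the flavanone under buffered, non-basic conditions that avoid retro-oxa-Michael opening, so C2 should keep its configuration.

**Step 11**
Reactants: 18 penta-O-benzyl flavanone
Product: 19 (2S)-5,7-dihydroxy-2-(4-{[5,7-dihydroxy-2-(4-hydroxyphenyl)-4-oxo-4H-chromen-3-yl]oxy}phenyl)-2,3-dihydro-4H-chromen-4-one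
Conditions: H2 (1 atm), 10% Pd/C, EtOAc/MeOH, rt
Reagents that add atoms: none
Why: Catalytic hydrogenolysis cleaves the five benzyl ethers under neutral conditions that should leave the diaryl ether, the chromone double bond and the base-labile C2 stereocentre intact, the reaction being stopped once hydrogen uptake ends.

**Compound list**

1 | 1-[2,4-bis(benzyloxy)-6-hydroxyphenyl]ethan-1-one | CC(=O)c1c(O)cc(OCc2ccccc2)cc1OCc1ccccc1 | starting material
2 | 4-(benzyloxy)benzaldehyde | O=Cc1ccc(OCc2ccccc2)cc1 | starting material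
3 | (2E)-1-[2,4-bis(benzyloxy)-6-hydroxyphenyl]-3-[4-(benzyloxy)phenyl]prop-2-en-1-one | O=C(/C=C/c1ccc(OCc2ccccc2)cc1)c1c(O)cc(OCc2ccccc2)cc1OCc1ccccc1 | intermediate
4 | 5,7-bis(benzyloxy)-2-[4-(benzyloxy)phenyl]-4H-chromen-4-one | O=c1cc(-c2ccc(OCc3ccccc3)cc2)oc2cc(OCc3ccccc3)cc(OCc3ccccc3)c12 | intermediate
5 | racemic 2,3-epoxide of 4 (5,7-bis(benzyloxy)-1a-[4-(benzyloxy)phenyl]-1a,7a-dihydro-7H-oxireno[2,3-b]chromen-7-one) | O=C1C2OC2(c2ccc(OCc3ccccc3)cc2)Oc2cc(OCc3ccccc3)cc(OCc3ccccc3)c21 | intermediate
6 | 5,7-bis(benzyloxy)-2-[4-(benzyloxy)phenyl]-3-hydroxy-4H-chromen-4-one (KfOH) | O=c1c(O)c(-c2ccc(OCc3ccccc3)cc2)oc2cc(OCc3ccccc3)cc(OCc3ccccc3)c12 | intermediate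
7 | 4-fluorobenzaldehyde | O=Cc1ccc(F)cc1 | starting material
8 | 4-({5,7-bis(benzyloxy)-2-[4-(benzyloxy)phenyl]-4-oxo-4H-chromen-3-yl}oxy)benzaldehyde | O=Cc1ccc(Oc2c(-c3ccc(OCc4ccccc4)cc3)oc3cc(OCc4ccccc4)cc(OCc4ccccc4)c3c2=O)cc1 | intermediate
9 | malonic acid | OC(=O)CC(=O)O | starting material
10 | (2E)-3-[4-(Kf-oxy)phenyl]prop-2-enoic acid | OC(=O)/C=C/c1ccc(Oc2c(-c3ccc(OCc4ccccc4)cc3)oc3cc(OCc4ccccc4)cc(OCc4ccccc4)c3c2=O)cc1 | intermediate
11 | 2,4,6-trihydroxybenzaldehyde | O=Cc1c(O)cc(O)cc1O | starting material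
12 | 2,4-bis(benzyloxy)-6-hydroxybenzaldehyde | O=Cc1c(O)cc(OCc2ccccc2)cc1OCc1ccccc1 | intermediate
13 | (2E)-3-[4-(Kf-oxy)phenyl]prop-2-enoyl chloride | ClC(=O)/C=C/c1ccc(Oc2c(-c3ccc(OCc4ccccc4)cc3)oc3cc(OCc4ccccc4)cc(OCc4ccccc4)c3c2=O)cc1 | intermediate
14 | 3,5-bis(benzyloxy)-2-formylphenyl (2E)-3-[4-(Kf-oxy)phenyl]prop-2-enoate | O=Cc1c(OC(=O)/C=C/c2ccc(Oc3c(-c4ccc(OCc5ccccc5)cc4)oc4cc(OCc5ccccc5)cc(OCc5ccccc5)c4c3=O)cc2)cc(OCc2ccccc2)cc1OCc1ccccc1 | intermediate
15 | cis-fused β-lactone: 5,7-bis(benzyloxy)-2-[4-(Kf-oxy)phenyl]chromane with a C3–C(=O)–O–C4 oxetanone bridge anti to the C2 aryl group, C2 as in 16 | O=C1O[C@H]2c3c(OCc4ccccc4)cc(OCc4ccccc4)cc3O[C@H](c3ccc(Oc4c(-c5ccc(OCc6ccccc6)cc5)oc5cc(OCc6ccccc6)cc(OCc6ccccc6)c5c4=O)cc3)[C@@H]12 | intermediate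
16 | (2S)-5,7-bis(benzyloxy)-2-[4-(Kf-oxy)phenyl]-2H-chromene | C1=C[C@@H](c2ccc(Oc3c(-c4ccc(OCc5ccccc5)cc4)oc4cc(OCc5ccccc5)cc(OCc5ccccc5)c4c3=O)cc2)Oc2cc(OCc3ccccc3)cc(OCc3ccccc3)c21 | intermediate
17 | (2S)-5,7-bis(benzyloxy)-2-[4-(Kf-oxy)phenyl]-3,4-dihydro-2H-chromen-4-ol (both C4 epimers) | OC1C[C@@H](c2ccc(Oc3c(-c4ccc(OCc5ccccc5)cc4)oc4cc(OCc5ccccc5)cc(OCc5ccccc5)c4c3=O)cc2)Oc2cc(OCc3ccccc3)cc(OCc3ccccc3)c21 | intermediate
18 | (2S)-5,7-bis(benzyloxy)-2-[4-(Kf-oxy)phenyl]-2,3-dihydro-4H-chromen-4-one | O=C1C[C@@H](c2ccc(Oc3c(-c4ccc(OCc5ccccc5)cc4)oc4cc(OCc5ccccc5)cc(OCc5ccccc5)c4c3=O)cc2)Oc2cc(OCc3ccccc3)cc(OCc3ccccc3)c21 | intermediate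
19 | (2S)-5,7-dihydroxy-2-(4-{[5,7-dihydroxy-2-(4-hydroxyphenyl)-4-oxo-4H-chromen-3-yl]oxy}phenyl)-2,3-dihydro-4H-chromen-4-one | O=C1C[C@@H](c2ccc(Oc3c(-c4ccc(O)cc4)oc4cc(O)cc(O)c4c3=O)cc2)Oc2cc(O)cc(O)c21 | target

**Step count and risks**

Total step count: 11. Longest linear sequence: 10 steps (steps 1 to 5 and 7 to 11); step 6 is a one-step branch.

Steps most likely to fail:

1. Step 8 (proposed new method). The released phenoxide may return only by degenerate 1,2-acyl transfer so that conjugate addition and turnover do not occur, or it may add with poor facial selectivity. The fallback uses known chemistry, sets out from aldehyde 8 and salicylaldehyde 12, and returns at 16.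
   - Aldehyde 8 is homologated with (triphenylphosphoranylidene)acetaldehyde (toluene, 80 °C) to (2E)-3-[4-(Kf-oxy)phenyl]prop-2-enal F1.
   - F1 and 12 undergo the aminocatalytic domino oxa-Michael/aldol condensation with (S)-2-[diphenyl(trimethylsilyloxy)methyl]pyrrolidine (20 mol %) and 2-nitrobenzoic acid (20 mol %) in toluene over molecular sieves. Iminium oxa-Michael addition on the Si face, then enamine aldol condensation, should give (2R)-5,7-bis(benzyloxy)-2-[4-(Kf-oxy)phenyl]-2H-chromene-3-carbaldehyde F2. The descriptor R here is the same spatial arrangement as 2S in 16, because the formyl group raises the rank of C3.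
   - Tsuji–Wilkinson decarbonylation of F2 with RhCl(PPh3)3 (stoichiometric, toluene, 90 °C, dark) gives 16.

2. Step 9. Hydrogen-atom transfer may also reach the chromone double bond, the electron-rich 2H-chromene may be oxidised to a flavylium ion, or the C4 radical may dimerise. The fallback sets out from 16 and returns at 17 by a polar Markovnikov hydration.
   - Oxymercuration with Hg(OAc)2 in THF/H2O at 0 °C gives the trans organomercurial (2R)-3-(acetoxymercurio)-5,7-bis(benzyloxy)-2-[4-(Kf-oxy)phenyl]-3,4-dihydro-2H-chromen-4-ol F3, with the hydroxyl on the cation-stabilising benzylic C4.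
   - Demercuration with NaBH4 in aqueous NaOH at 0 °C gives 17.

3. Step 4. Addition of the hindered, delocalised flavonolate to the weakly activated fluoroarene may be slow, and the flavonolate may degrade oxidatively at the temperature needed. The fallback sets out from 6 and returns at 8: metal-free ligand-coupling O-arylation with (4-formylphenyl)(2,4,6-trimethoxyphenyl)iodonium tosylate and t-BuOK in THF at rt. This is the known O-arylation of phenols and enols with diaryliodonium salts, in which the electron-poor aryl group is transferred. It forms no new compound (entry F0).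

**Further compounds**

F1 | step 8 | (2E)-3-[4-(Kf-oxy)phenyl]prop-2-enal | O=C/C=C/c1ccc(Oc2c(-c3ccc(OCc4ccccc4)cc3)oc3cc(OCc4ccccc4)cc(OCc4ccccc4)c3c2=O)cc1
F2 | step 8 | (2R)-5,7-bis(benzyloxy)-2-[4-(Kf-oxy)phenyl]-2H-chromene-3-carbaldehyde | O=CC1=Cc2c(OCc3ccccc3)cc(OCc3ccccc3)cc2O[C@@H]1c1ccc(Oc2c(-c3ccc(OCc4ccccc4)cc3)oc3cc(OCc4ccccc4)cc(OCc4ccccc4)c3c2=O)cc1
F3 | step 9 | (2R)-3-(acetoxymercurio)-5,7-bis(benzyloxy)-2-[4-(Kf-oxy)phenyl]-3,4-dihydro-2H-chromen-4-ol (Hg anti to the C2 aryl group, OH trans to Hg) | O[C@H]1[C@H]([Hg]OC(C)=O)[C@@H](c2ccc(Oc3c(-c4ccc(OCc5ccccc5)cc4)oc4cc(OCc5ccccc5)cc(OCc5ccccc5)c4c3=O)cc2)Oc2cc(OCc3ccccc3)cc(OCc3ccccc3)c21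
F0 | step 4 | none | none
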